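**Plan**

Numbering: C1 ketone, C4 carbinol, C6 acyloxy carbon, C7/C8 lactone fusion (O on C8), C10 methyl-bearing CH, C11–C13 methylene-lactone carbons. Retrosynthetic cuts, in order: the C6 ester and the Si–O bond; the lactone at C7–C11, C12–O8 and C11=C13 (back to an E C6=C7 alkene beside the C8 carbinol); C10–CH3 and C8–C9 with re-formation of C1–C6; then the enol-ether C8–O bond, C4–CH3, C6–C7 and C1–vinyl.
Enabling feature: in the ring C1…C10 the ketone C1 reaches the lactone carbinol C8 through C10 and C9, and C6 lies straight across from C1. C1–C2–C3–C4–C5–C6 is therefore the imprint of a cyclohexanol bearing alkenyl groups on C1 and C6, whose [3,3] shift breaks C1–C6 and makes C8–C9.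
Forward: the six-membered ring comes from a quinol (C1 vinyl carbinol), dressed by conjugate addition at C6 and methyl addition at C4. The ten-membered ring arises by anionic oxy-Cope ring expansion with methylation of the C1/C10 enolate. The lactone ring is closed last from an O8-tethered phosphonoacetate onto a C6–C7 epoxide, then methylenation, C6 acylation, desilylation.
Stereochemistry: C6 and C1 of the cyclohexanol from the (S)-BINAP–rhodium desymmetrisation with delivery on the hydroxyl face; C4 from equatorial methyl addition to the anchored ring; C8 by chair chirality transfer from C6 (which is consumed); C10 by attack of iodomethane on the exposed enolate face; C6 and C7 by hydroxyl-directed epoxidation of the E-alkene and inversion at C7.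

Key step: step 8

Assumption: the γ-hydroxy ketones 16, 21 and 23 are taken to exist and react in the open hydroxy-ketone form drawn for the target (the ten-membered ketone resists transannular hemiketal formation).

**Route**

Step 1
Reactants: 1 4,4-dimethoxycyclohexa-2,5-dien-1-one; 2 vinylmagnesium bromide
Product: 4 4-hydroxy-4-vinylcyclohexa-2,5-dien-1-one, via ketal carbinol 3 (not isolated)
Conditions: CH2=CHMgBr, THF, −78 °C; then 1 M aq. HCl, 0 °C
Reagents that add atoms: water, O
Why: Grignard 1,2-addition to the carbonyl of a quinone monoketal followed by mild acid hydrolysis of the dimethyl ketal is the standard entry to 4-substituted quinols; 4 is prochiral, so no stereocentre is set.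

Step 2
Reactants: 4 4-hydroxy-4-vinylcyclohexa-2,5-dien-1-one; 5 (E)-2-(trimethylsilyl)vinylboronic acid pinacol ester
Product: 6 (4S,5S)-4-ethenyl-4-hydroxy-5-[(E)-2-(trimethylsilyl)ethenyl]cyclohex-2-en-1-one
Conditions: [RhCl(C2H4)2]2 (1.5 mol %), (S)-BINAP (3.3 mol %), aq. KOH (0.5 equiv), 1,4-dioxane, 40 °C
Reagents that add atoms: none
Why: Rhodium-catalysed asymmetric 1,4-addition of an alkenylboronate (Hayashi–Miyaura reaction) desymmetrises the dienone; (S)-BINAP is expected to select one enantiotopic enone arm in the sense known for cyclohex-2-enones (sets C6), and delivery on the face of the small, rhodium-binding hydroxyl places the new group cis to OH and trans to vinyl (fixes C1).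

Step 3
Reactants: 6 (4S,5S)-4-ethenyl-4-hydroxy-5-[(E)-2-(trimethylsilyl)ethenyl]cyclohex-2-en-1-one
Product: 7 (3S,4R)-4-ethenyl-4-hydroxy-3-[(E)-2-(trimethylsilyl)ethenyl]cyclohexan-1-one
Conditions: [(Ph3P)CuH]6 (0.4 equiv), wet toluene, 23 °C
Reagents that add atoms: none
Why: Conjugate reduction by the phosphine-stabilised copper hydride is selective for the enone over the vinyl group, the vinylsilane and the ketone, and touches no stereocentre (C6 is β to the carbonyl and cannot epimerise).

Step 4
Reactants: 7 (3S,4R)-4-ethenyl-4-hydroxy-3-[(E)-2-(trimethylsilyl)ethenyl]cyclohexan-1-one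
Product: 8 (1R,2S,4S)-1-ethenyl-4-methyl-2-[(E)-2-(trimethylsilyl)ethenyl]cyclohexane-1,4-diol
Conditions: MeLi (3 equiv), LiClO4 (3 equiv), Et2O, −78 °C; H2O
Reagents that add atoms: methyllithium, [Li]C
Why: Carbonyl addition to a cyclohexanone anchored by two equatorial alkenyl groups; salt-modified methyllithium is expected to attack equatorially as with 4-substituted cyclohexanones, giving the axial C4–OH and the equatorial methyl cis to the C6 alkenyl group.

Step 5
Reactants: 8 (1R,2S,4S)-1-ethenyl-4-methyl-2-[(E)-2-(trimethylsilyl)ethenyl]cyclohexane-1,4-diol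
Product: 9 (1R,2S,4S)-1-ethenyl-4-methyl-4-(triethylsilyloxy)-2-[(E)-2-(trimethylsilyl)ethenyl]cyclohexan-1-ol
Conditions: Et3SiOTf (1.1 equiv), 2,6-lutidine, CH2Cl2, −78 °C
Reagents that add atoms: triethylsilyl trifluoromethanesulfonate, CC[Si](CC)(CC)OS(=O)(=O)C(F)(F)F
Why: Silyl triflate silylation should distinguish the two tertiary alcohols by hindrance, the methyl carbinol at C4 (two methylene neighbours) reacting before the vinyl carbinol at C1 (branched neighbour).

Step 6
Reactants: 9 (1R,2S,4S)-1-ethenyl-4-methyl-4-(triethylsilyloxy)-2-[(E)-2-(trimethylsilyl)ethenyl]cyclohexan-1-ol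
Product: 10 (1R,2S,4S)-1-ethenyl-2-[(E)-2-iodoethenyl]-4-methyl-4-(triethylsilyloxy)cyclohexan-1-ol
Conditions: NIS, MeCN/ClCH2CN (4:1), 0 °C
Reagents that add atoms: N-iodosuccinimide, O=C1CCC(=O)N1I
Why: Ipso-iododesilylation of an (E)-alkenylsilane in nitrile solvent goes through the β-silyl cation with retention of geometry, and the vinylsilane is far more nucleophilic than the monosubstituted vinyl group.

Step 7
Reactants: 10 (1R,2S,4S)-1-ethenyl-2-[(E)-2-iodoethenyl]-4-methyl-4-(triethylsilyloxy)cyclohexan-1-ol; 11 4-methoxybenzyl alcohol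
Product: 12 (1R,2S,4S)-1-ethenyl-2-[(E)-2-(4-methoxybenzyloxy)ethenyl]-4-methyl-4-(triethylsilyloxy)cyclohexan-1-ol
Conditions: CuI (10 mol %), 3,4,7,8-tetramethyl-1,10-phenanthroline (20 mol %), Cs2CO3, toluene, 80 °C
Reagents that add atoms: none
Why: Copper-catalysed Ullmann-type C–O coupling of an alkenyl iodide with a primary alcohol is stereoretentive, so the E enol ether should result; the hindered tertiary hydroxyl does not compete and cannot reach the trans-disposed C–I bond.

Step 8
Reactants: 12 (1R,2S,4S)-1-ethenyl-2-[(E)-2-(4-methoxybenzyloxy)ethenyl]-4-methyl-4-(triethylsilyloxy)cyclohexan-1-ol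
Product: 15 (2R,4S,5E,8S)-4-(4-methoxybenzyloxy)-2,8-dimethyl-8-(triethylsilyloxy)cyclodec-5-en-1-one, via potassium alkoxide 13 (not isolated), via potassium enolate 14 (not isolated)
Conditions: KN(SiMe3)2 (1.1 equiv), 18-crown-6, THF, 0 → 25 °C; then MeI, −78 °C
Reagents that add atoms: iodomethane, CI
Why: Deprotonation gives alkoxide 13, whose oxyanion weakens the C1–C6 bond so that the anionic oxy-Cope [3,3] shift (C1–C6 broken, C8–C9 formed) should run near room temperature to the ring-expanded enolate 14. The closest known reaction type is the anionic oxy-Cope ring expansion of trans-1,2-dialkenylcyclohexanols to (E)-cyclodec-5-enones with in-flask C-alkylation of the regiodefined enolate. The ten-membered ring is closed by ring enlargement (six ring atoms plus the four alkenyl carbons) through a six-centre chair transition state, not by end-to-end cyclisation. C8 is set by that chair: the trans-diequatorial alkenyl groups and the E enol ether put both ring bonds and the OPMB group equatorial, so the chirality of C6 is relayed to (S)-C8 and the new C6=C7 bond is E. C10 is set when iodomethane attacks the ring-E enolate on its exposed face in the crossed conformation handed down by the chair, which in this model gives the 10R methyl group; a proton entering a methyl-bearing enolate on that same face would give the epimer, which is why C1 carries vinyl and not isopropenyl. The step needs chair over boat and C- over O-alkylation at C10 only, secured by the diequatorial substrate, the regiodefined enolate, the soft electrophile and the low quench temperature.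

Step 9
Reactants: 15 (2R,4S,5E,8S)-4-(4-methoxybenzyloxy)-2,8-dimethyl-8-(triethylsilyloxy)cyclodec-5-en-1-one
Product: 16 (2R,4S,5E,8S)-4-hydroxy-2,8-dimethyl-8-(triethylsilyloxy)cyclodec-5-en-1-one
Conditions: DDQ, CH2Cl2/pH 7 buffer (10:1), 0 °C
Reagents that add atoms: none
Why: Oxidative PMB cleavage by DDQ (benzylic oxocarbenium ion hydrolysed by the buffer) frees the C8 allylic alcohol without affecting the silyl ether, the alkene, the ketone or any stereocentre.

Step 10
Reactants: 16 (2R,4S,5E,8S)-4-hydroxy-2,8-dimethyl-8-(triethylsilyloxy)cyclodec-5-en-1-one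
Product: 17 (1R,2S,4R,8S,10R)-2-hydroxy-4,8-dimethyl-8-(triethylsilyloxy)-11-oxabicyclo[8.1.0]undecan-5-one
Conditions: mCPBA, NaHCO3, CH2Cl2, 0 °C
Reagents that add atoms: 3-chloroperoxybenzoic acid, OOC(=O)c1cccc(Cl)c1
Why: Hydroxyl-directed peracid epoxidation; with H8 eclipsing the alkene and O8 pseudo-equatorial (the arrangement left by the chair), the peripheral face of the E-alkene is also the hydrogen-bond-directed one, so oxygen should add syn to O8 to give the threo (6R,7R) trans-epoxide.

Step 11
Reactants: 17 (1R,2S,4R,8S,10R)-2-hydroxy-4,8-dimethyl-8-(triethylsilyloxy)-11-oxabicyclo[8.1.0]undecan-5-one; 18 (diethoxyphosphoryl)acetic acid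
Product: 19 (1S,2S,4R,8S,10R)-4,8-dimethyl-5-oxo-8-(triethylsilyloxy)-11-oxabicyclo[8.1.0]undecan-2-yl (diethoxyphosphoryl)acetate
Conditions: DCC, DMAP (cat.), CH2Cl2, 0 → 23 °C
Reagents that add atoms: none
Why: Steglich esterification of the secondary alcohol is near-neutral and leaves the epoxide, the ketone and the C10 centre untouched (the descriptor at C7 changes by priority only).

Step 12
Reactants: 19 (1S,2S,4R,8S,10R)-4,8-dimethyl-5-oxo-8-(triethylsilyloxy)-11-oxabicyclo[8.1.0]undecan-2-yl (diethoxyphosphoryl)acetate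
Product: 21 (4S,6R,7R,8S,10R)-6-hydroxy-1-oxo-4-(triethylsilyloxy)germacr-11(13)-en-12,8-olide, via sodium phosphonolactone 20 (not isolated)
Conditions: NaH (1.05 equiv), THF, 0 → 45 °C; then (CH2O)n, 0 → 23 °C
Reagents that add atoms: formaldehyde (from paraformaldehyde), C=O
Why: Proposed new method: the sodium phosphonoacetate carbanion held on O8 should open the oxirane at C7 in a 5-exo-tet sense with inversion (O8 and C11 end cis on the new ring, the oxirane oxygen stays on C6 with retention), the C6 alkoxide is quenched at once by the acidic C11–H to give the stabilised anion 20, and this undergoes Horner–Wadsworth–Emmons olefination with formaldehyde; the closest known reaction types are intramolecular epoxide opening by stabilised carbanions (epoxynitrile cyclisation), 5-exo delivery of O-tethered nucleophiles to C2 of 2,3-epoxy alcohols and the tethered phosphonoacetate Michael addition–olefination used for lactone annulation, the phosphoryl group giving the carbanion the freedom that a simple ester enolate inside a forming five-membered ring lacks, while the ten-membered ketone and C10–H are much poorer partners for this weakly basic anion.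

Step 13
Reactants: 21 (4S,6R,7R,8S,10R)-6-hydroxy-1-oxo-4-(triethylsilyloxy)germacr-11(13)-en-12,8-olide
Product: 22 (4S,6R,7S,8S,10R)-6-(2-methylpropanoyloxy)-1-oxo-4-(triethylsilyloxy)germacr-11(13)-en-12,8-olide
Conditions: (i-PrCO)2O, DMAP, Et3N, CH2Cl2, 0 °C
Reagents that add atoms: isobutyric anhydride, CC(C)C(=O)OC(=O)C(C)C
Why: DMAP-catalysed acylation of the only free hydroxyl under weakly basic conditions should outpace translactonisation and retains the C6 configuration.

Step 14
Reactants: 22 (4S,6R,7S,8S,10R)-6-(2-methylpropanoyloxy)-1-oxo-4-(triethylsilyloxy)germacr-11(13)-en-12,8-olide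
Product: 23 (4S,6R,7S,8S,10R)-4-hydroxy-6-(2-methylpropanoyloxy)-1-oxogermacr-11(13)-en-12,8-olide
Conditions: HF·pyridine, THF/pyridine, 0 → 23 °C
Reagents that add atoms: none
Why: Buffered fluoride desilylation cleaves the tertiary triethylsilyl ether without base, sparing the α-methylene lactone, the ester and the enolisable C10 centre.

**Compound list**

1 | 4,4-dimethoxycyclohexa-2,5-dien-1-one | COC1(OC)C=CC(=O)C=C1 | starting material
2 | vinylmagnesium bromide | C=C[Mg]Br | starting material
3 | 4,4-dimethoxy-1-vinylcyclohexa-2,5-dien-1-ol (ketal carbinol, not isolated) | C=CC1(O)C=CC(OC)(OC)C=C1 | intermediate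
4 | 4-hydroxy-4-vinylcyclohexa-2,5-dien-1-one | C=CC1(O)C=CC(=O)C=C1 | intermediate
5 | (E)-2-(trimethylsilyl)vinylboronic acid pinacol ester | C[Si](C)(C)/C=C/B1OC(C)(C)C(C)(C)O1 | starting material
6 | (4S,5S)-4-ethenyl-4-hydroxy-5-[(E)-2-(trimethylsilyl)ethenyl]cyclohex-2-en-1-one | C=C[C@]1(O)C=CC(=O)C[C@H]1/C=C/[Si](C)(C)C | intermediate
7 | (3S,4R)-4-ethenyl-4-hydroxy-3-[(E)-2-(trimethylsilyl)ethenyl]cyclohexan-1-one | C=C[C@]1(O)CCC(=O)C[C@H]1/C=C/[Si](C)(C)C | intermediate
8 | (1R,2S,4S)-1-ethenyl-4-methyl-2-[(E)-2-(trimethylsilyl)ethenyl]cyclohexane-1,4-diol | C=C[C@]1(O)CC[C@](C)(O)C[C@H]1/C=C/[Si](C)(C)C | intermediate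
9 | (1R,2S,4S)-1-ethenyl-4-methyl-4-(triethylsilyloxy)-2-[(E)-2-(trimethylsilyl)ethenyl]cyclohexan-1-ol | C=C[C@]1(O)CC[C@](C)(O[Si](CC)(CC)CC)C[C@H]1/C=C/[Si](C)(C)C | intermediate
10 | (1R,2S,4S)-1-ethenyl-2-[(E)-2-iodoethenyl]-4-methyl-4-(triethylsilyloxy)cyclohexan-1-ol | C=C[C@]1(O)CC[C@](C)(O[Si](CC)(CC)CC)C[C@H]1/C=C/I | intermediate
11 | 4-methoxybenzyl alcohol | COc1ccc(CO)cc1 | starting material
12 | (1R,2S,4S)-1-ethenyl-2-[(E)-2-(4-methoxybenzyloxy)ethenyl]-4-methyl-4-(triethylsilyloxy)cyclohexan-1-ol | C=C[C@]1(O)CC[C@](C)(O[Si](CC)(CC)CC)C[C@H]1/C=C/OCc1ccc(OC)cc1 | intermediate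
13 | potassium (1R,2S,4S)-1-ethenyl-2-[(E)-2-(4-methoxybenzyloxy)ethenyl]-4-methyl-4-(triethylsilyloxy)cyclohexan-1-olate (not isolated) | [K+].C=C[C@]1([O-])CC[C@](C)(O[Si](CC)(CC)CC)C[C@H]1/C=C/OCc1ccc(OC)cc1 | intermediate
14 | potassium (1Z,4S,5E,8S)-4-(4-methoxybenzyloxy)-8-methyl-8-(triethylsilyloxy)cyclodeca-1,5-dien-1-olate (not isolated) | [K+].[O-]/C1=C\C[C@H](OCc2ccc(OC)cc2)/C=C/C[C@@](C)(O[Si](CC)(CC)CC)CC1 | intermediate
15 | (2R,4S,5E,8S)-4-(4-methoxybenzyloxy)-2,8-dimethyl-8-(triethylsilyloxy)cyclodec-5-en-1-one | O=C1CC[C@](C)(O[Si](CC)(CC)CC)C/C=C/[C@@H](OCc2ccc(OC)cc2)C[C@H]1C | intermediate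
16 | (2R,4S,5E,8S)-4-hydroxy-2,8-dimethyl-8-(triethylsilyloxy)cyclodec-5-en-1-one | O=C1CC[C@](C)(O[Si](CC)(CC)CC)C/C=C/[C@@H](O)C[C@H]1C | intermediate
17 | (1R,2S,4R,8S,10R)-2-hydroxy-4,8-dimethyl-8-(triethylsilyloxy)-11-oxabicyclo[8.1.0]undecan-5-one | O=C1CC[C@](C)(O[Si](CC)(CC)CC)C[C@H]2O[C@@H]2[C@@H](O)C[C@H]1C | intermediate
18 | (diethoxyphosphoryl)acetic acid | OC(=O)CP(=O)(OCC)OCC | starting material
19 | (1S,2S,4R,8S,10R)-4,8-dimethyl-5-oxo-8-(triethylsilyloxy)-11-oxabicyclo[8.1.0]undecan-2-yl (diethoxyphosphoryl)acetate | O=C1CC[C@](C)(O[Si](CC)(CC)CC)C[C@H]2O[C@@H]2[C@@H](OC(=O)CP(=O)(OCC)OCC)C[C@H]1C | intermediate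
20 | sodium salt (C11 carbanion) of (4S,6R,7R,8S,10R)-11-(diethoxyphosphoryl)-6-hydroxy-1-oxo-4-(triethylsilyloxy)germacran-12,8-olide (not isolated) | [Na+].CCOP(=O)(OCC)[C-]1C(=O)O[C@H]2C[C@@H](C)C(=O)CC[C@](C)(O[Si](CC)(CC)CC)C[C@@H](O)[C@@H]12 | intermediate
21 | (4S,6R,7R,8S,10R)-6-hydroxy-1-oxo-4-(triethylsilyloxy)germacr-11(13)-en-12,8-olide | C=C1C(=O)O[C@H]2C[C@@H](C)C(=O)CC[C@](C)(O[Si](CC)(CC)CC)C[C@@H](O)[C@@H]12 | intermediate
22 | (4S,6R,7S,8S,10R)-6-(2-methylpropanoyloxy)-1-oxo-4-(triethylsilyloxy)germacr-11(13)-en-12,8-olide | C=C1C(=O)O[C@H]2C[C@@H](C)C(=O)CC[C@](C)(O[Si](CC)(CC)CC)C[C@@H](OC(=O)C(C)C)[C@@H]12 | intermediate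
23 | (4S,6R,7S,8S,10R)-4-hydroxy-6-(2-methylpropanoyloxy)-1-oxogermacr-11(13)-en-12,8-olide | C=C1C(=O)O[C@H]2C[C@@H](C)C(=O)CC[C@](C)(O)C[C@@H](OC(=O)C(C)C)[C@@H]12 | target

**Count**

Total steps: 14. Longest linear sequence: 14 steps (1 → 23).

**Steps most likely to fail**

Step 12. The tethered carbanion may not reach the backside of C7: the nucleophilic carbon sits inside the ring being formed, and the ring must first rotate about C7–C8 to move C9 out of that trajectory. O-alkylation or plain recovery would then take over.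

Step 8. The electrophile may enter the ring enolate from the unintended face after conformational equilibration, or proton exchange between enolate and product may cause over-methylation. The fallback sets out from 1, returns at 15, and makes a proton rather than a methyl group the entering group at C10, so a facial bias that misdirects methylation would now deliver 15. Isopropenylmagnesium bromide in place of 2 would give, via the ketal carbinol 4,4-dimethoxy-1-(prop-1-en-2-yl)cyclohexa-2,5-dien-1-ol F1, the quinol 4-hydroxy-4-(prop-1-en-2-yl)cyclohexa-2,5-dien-1-one F2. The conditions of steps 2 to 7 would then lead through the silylvinyl enone F3, the saturated ketone F4, the diol F5, the triethylsilyl ether F6 and the iodoalkene F7 to the PMB enol ether F8. KN(SiMe3)2 and 18-crown-6 would convert F8 into its potassium alkoxide F9 and, by the same [3,3] shift, into the methyl-bearing potassium enolate F10. Quenching F10 at −78 °C with acetic acid instead of iodomethane would give 15.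

Step 10. Facial selectivity may be poor: epoxidation through the rotamer with O8 in the alkene plane would give the erythro epoxide, which could only lead to a trans-fused lactone. The fallback sets out from 16, returns at 17, and replaces substrate direction by reagent control: Shi epoxidation with the D-fructose-derived ketone, KHSO5 (as Oxone), K2CO3 buffer, MeCN/dimethoxymethane/H2O, 0 °C. This catalyst delivers oxygen to trans-disubstituted alkenes in the (R,R) sense required here, and no new compound is involved.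

**Further compounds**

F1 | step 8 | 4,4-dimethoxy-1-(prop-1-en-2-yl)cyclohexa-2,5-dien-1-ol | C=C(C)C1(O)C=CC(OC)(OC)C=C1
F2 | step 8 | 4-hydroxy-4-(prop-1-en-2-yl)cyclohexa-2,5-dien-1-one | C=C(C)C1(O)C=CC(=O)C=C1
F3 | step 8 | (4S,5S)-4-hydroxy-4-(prop-1-en-2-yl)-5-[(E)-2-(trimethylsilyl)ethenyl]cyclohex-2-en-1-one | C=C(C)[C@]1(O)C=CC(=O)C[C@H]1/C=C/[Si](C)(C)C
F4 | step 8 | (3S,4S)-4-hydroxy-4-(prop-1-en-2-yl)-3-[(E)-2-(trimethylsilyl)ethenyl]cyclohexan-1-one | C=C(C)[C@]1(O)CCC(=O)C[C@H]1/C=C/[Si](C)(C)C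
F5 | step 8 | (1S,2S,4S)-4-methyl-1-(prop-1-en-2-yl)-2-[(E)-2-(trimethylsilyl)ethenyl]cyclohexane-1,4-diol | C=C(C)[C@]1(O)CC[C@](C)(O)C[C@H]1/C=C/[Si](C)(C)C
F6 | step 8 | (1S,2S,4S)-4-methyl-1-(prop-1-en-2-yl)-4-(triethylsilyloxy)-2-[(E)-2-(trimethylsilyl)ethenyl]cyclohexan-1-ol | C=C(C)[C@]1(O)CC[C@](C)(O[Si](CC)(CC)CC)C[C@H]1/C=C/[Si](C)(C)C
F7 | step 8 | (1S,2S,4S)-2-[(E)-2-iodoethenyl]-4-methyl-1-(prop-1-en-2-yl)-4-(triethylsilyloxy)cyclohexan-1-ol | C=C(C)[C@]1(O)CC[C@](C)(O[Si](CC)(CC)CC)C[C@H]1/C=C/I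
F8 | step 8 | (1S,2S,4S)-2-[(E)-2-(4-methoxybenzyloxy)ethenyl]-4-methyl-1-(prop-1-en-2-yl)-4-(triethylsilyloxy)cyclohexan-1-ol | C=C(C)[C@]1(O)CC[C@](C)(O[Si](CC)(CC)CC)C[C@H]1/C=C/OCc1ccc(OC)cc1
F9 | step 8 | potassium (1S,2S,4S)-2-[(E)-2-(4-methoxybenzyloxy)ethenyl]-4-methyl-1-(prop-1-en-2-yl)-4-(triethylsilyloxy)cyclohexan-1-olate | [K+].C=C(C)[C@]1([O-])CC[C@](C)(O[Si](CC)(CC)CC)C[C@H]1/C=C/OCc1ccc(OC)cc1
F10 | step 8 | potassium (1Z,4S,5E,8S)-4-(4-methoxybenzyloxy)-2,8-dimethyl-8-(triethylsilyloxy)cyclodeca-1,5-dien-1-olate | [K+].[O-]/C1=C(/C)C[C@H](OCc2ccc(OC)cc2)/C=C/C[C@@](C)(O[Si](CC)(CC)CC)CC1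
F0 | step 10 | none | none
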